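The C10 side chain is not attached as a geranyl unit. It is grown on ring A by cutting C4''–C5''. The feature exploited is that C6''–O sits γ,δ to the C2''=C3'' alkene (a Claisen retron). In addition, the terminus C6''H(OH)–C7''(CH3)=C8''H2 repeats, one isoprene unit further out, the motif ArCH2–CH(OH)–C(CH3)=CH2. Enol-ether Claisen rearrangement of this racemic C5 carbinol with 2-methoxy-3-methylbuta-1,3-diene forms C4''–C5'', sets the (E)-alkene, erases the racemic centre and delivers the C6'' isopropenyl ketone in one operation. Two trisubstituted alkenes never need to be told apart. Catalytic enantioselective reduction then sets C6''(R), and the cinnamoyl unit enters at C1' by aryllithium acylation.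

Key step: step 7

Remark: ring A is the acylated resorcinol ring (C1'–C6') and the side chain is C1''–C8''. CIP analysis of the given SMILES gives (6''R), (2''E) and an (E)-enone. Racemic compounds are written without stereo marks.

Step 1
Reactants: 1 resorcinol
Product: 2 1,3-bis(methoxymethoxy)benzene
Conditions: NaH, MOMCl, DMF, 0 °C to rt
Reagents that add atoms: chloromethyl methyl ether (MOMCl), COCCl
Why: Williamson-type O-alkylation of the bis-phenoxide should give the bis-acetal, whose OMOM groups direct the lithiation in step 2, survive base, peracid, aluminium alkoxide and borane, and leave together under mild acid at the end.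

Step 2
Reactants: 2 1,3-bis(methoxymethoxy)benzene; 3 prenyl bromide (1-bromo-3-methylbut-2-ene)
Product: 5 1,3-bis(methoxymethoxy)-2-(3-methylbut-2-en-1-yl)benzene, via 2-lithio arene 4 (not isolated)
Conditions: n-BuLi, THF, 0 °C to rt; then 3, −78 °C to rt
Reagents that add atoms: none
Why: Directed ortho-metalation takes place at C2–H, the site flanked and acidified by both OMOM groups, and SN2 alkylation of aryllithium 4 by the primary allylic bromide should fix the C3'–C1'' bond between the two oxygens with no regioisomer problem.

Step 3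
Reactants: 5 1,3-bis(methoxymethoxy)-2-(3-methylbut-2-en-1-yl)benzene
Product: 6 3-{[2,6-bis(methoxymethoxy)phenyl]methyl}-2,2-dimethyloxirane (racemic)
Conditions: mCPBA, CH2Cl2, 0 °C
Reagents that add atoms: 3-chloroperoxybenzoic acid (mCPBA), OOC(=O)c1cccc(Cl)c1
Why: Prilezhaev epoxidation of the only alkene should be fast at 0 °C, and the racemic stereocentre formed here is of no consequence because it is erased in step 7.

Step 4
Reactants: 6 3-{[2,6-bis(methoxymethoxy)phenyl]methyl}-2,2-dimethyloxirane
Product: 7 3-{[3-bromo-2,6-bis(methoxymethoxy)phenyl]methyl}-2,2-dimethyloxirane (racemic)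
Conditions: NBS (1.0 equiv), MeCN, 0 °C, dark
Reagents that add atoms: N-bromosuccinimide, O=C1CCC(=O)N1Br
Why: Electrophilic aromatic bromination goes to the position para to one OMOM and ortho to the other (the future C1'), and it is placed here because 6 holds no alkene that could compete for the bromine source while the epoxide is inert to neutral NBS.

Step 5
Reactants: 7 3-{[3-bromo-2,6-bis(methoxymethoxy)phenyl]methyl}-2,2-dimethyloxirane
Product: 8 1-[3-bromo-2,6-bis(methoxymethoxy)phenyl]-3-methylbut-3-en-2-ol (racemic)
Conditions: Al(Oi-Pr)3, toluene, 110 °C; aqueous work-up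
Reagents that add atoms: none
Why: In this aluminium-alkoxide-promoted isomerisation of a trisubstituted epoxide to an allylic alcohol, aluminium weakens the tertiary C–O bond and an isopropoxide ligand removes a syn methyl proton through a cyclic transition state, so that oxygen stays on the secondary carbon and the 1,1-disubstituted alkene results.

Step 6
Reactants: 9 3-methylbut-3-en-2-one (methyl isopropenyl ketone)
Product: 11 2-methoxy-3-methylbuta-1,3-diene, via dimethyl ketal 10 (not isolated)
Conditions: HC(OMe)3, MeOH, p-TsOH (cat.), rt; then KHSO4 (cat.), hydroquinone, distillation (bath 150 °C)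
Reagents that add atoms: trimethyl orthoformate, COC(OC)OC
Why: Orthoformate ketalisation followed by acid-catalysed loss of one methanol on distillation is the classical preparation of 2-alkoxy-1,3-dienes from enones, and the volatile diene leaves the acid as it forms.

Step 7
Reactants: 8 1-[3-bromo-2,6-bis(methoxymethoxy)phenyl]-3-methylbut-3-en-2-ol; 11 2-methoxy-3-methylbuta-1,3-diene
Product: 14 (E)-8-[3-bromo-2,6-bis(methoxymethoxy)phenyl]-2,6-dimethylocta-1,6-dien-3-one, via mixed ketal 12 (not isolated), via allyl dienyl ether 13 (not isolated)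
Conditions: 11 (excess), 2,4-dinitrophenol (cat.), hydroquinone (cat.), toluene, 110 °C, MeOH distilled off
Reagents that add atoms: none
Why: Weak-acid protonation of 11 at C1 gives an oxocarbenium ion that is captured by the hydroxyl of 8 to give mixed ketal 12, loss of methanol gives allyl dienyl ether 13, and 13 undergoes a concerted [3,3]-sigmatropic shift that makes C4''–C5'' and turns the C–O bond into the C6''=O group. The closest known reaction type is the enol-ether or ketal Claisen rearrangement (Marbet–Saucy variant) of 2-methylalk-1-en-3-ols, which is established for the iterative build-up of trans-trisubstituted polyene chains. No ring is closed, since the six-membered chair exists only in the transition state. No new stereocentre is made: the ArCH2 group takes the pseudo-equatorial position because the axial alternative meets the isopropenyl group on the oxygen-bearing vinyl carbon in a 1,3-diaxial contact, which secures the E geometry, and both enantiomers of 8 converge on the same achiral 14. The step needs exchange at the only free hydroxyl without loss of the aryl MOM acetals, which the weak acid, the aprotic medium and the removal of methanol should secure, and it needs suppression of diene and enone polymerisation, which excess 11, dilution and the inhibitor address.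

Step 8
Reactants: 14 (E)-8-[3-bromo-2,6-bis(methoxymethoxy)phenyl]-2,6-dimethylocta-1,6-dien-3-one
Product: 15 (3R,6E)-8-[3-bromo-2,6-bis(methoxymethoxy)phenyl]-2,6-dimethylocta-1,6-dien-3-ol
Conditions: (S)-2-methyl-CBS-oxazaborolidine (cat.), catecholborane, toluene, −78 °C; aqueous work-up
Reagents that add atoms: none
Why: In the Corey–Bakshi–Shibata reduction the ketone binds to the catalyst boron with the branched isopropenyl group as the large and the CH2 chain as the small substituent, so the (S)-catalyst should deliver hydride to the Si face and give the (R)-carbinol (the same sense as acetophenone to (R)-1-phenylethanol), while catecholborane at −78 °C leaves both alkenes and the aryl bromide alone.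

Step 9
Reactants: 16 4-hydroxybenzaldehyde
Product: 17 4-(methoxymethoxy)benzaldehyde
Conditions: NaH, MOMCl, DMF, 0 °C to rt
Reagents that add atoms: chloromethyl methyl ether (MOMCl), COCCl
Why: Williamson-type O-alkylation gives the ring B phenol the same acetal protection as ring A, so that one final operation frees all three phenols.

Step 10
Reactants: 17 4-(methoxymethoxy)benzaldehyde; 18 diethyl {2-[methoxy(methyl)amino]-2-oxoethyl}phosphonate
Product: 19 (E)-N-methoxy-3-[4-(methoxymethoxy)phenyl]-N-methylprop-2-enamide
Conditions: NaH, THF, 0 °C to rt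
Reagents that add atoms: none
Why: Horner–Wadsworth–Emmons olefination with a stabilised amide phosphonate should give the (E)-alkene and installs the Weinreb amide in the same step.

Step 11
Reactants: 15 (3R,6E)-8-[3-bromo-2,6-bis(methoxymethoxy)phenyl]-2,6-dimethylocta-1,6-dien-3-ol; 19 (E)-N-methoxy-3-[4-(methoxymethoxy)phenyl]-N-methylprop-2-enamide
Product: 22 (E)-1-{3-[(2E,6R)-6-hydroxy-3,7-dimethylocta-2,7-dien-1-yl]-2,4-bis(methoxymethoxy)phenyl}-3-[4-(methoxymethoxy)phenyl]prop-2-en-1-one, via dilithio species 20 (not isolated), via tetrahedral adduct 21 (not isolated)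
Conditions: n-BuLi (2.1 equiv), THF, −78 °C; then 19, −78 to 0 °C; H2O
Reagents that add atoms: none
Why: The first equivalent of n-BuLi makes the alkoxide and the second effects bromine–lithium exchange, which at −78 °C outruns deprotonation of the doubly activated C1'' methylene, and the hard aryllithium adds 1,2 to the Weinreb amide (Weinreb ketone synthesis) to give chelated adduct 21, which collapses to the enone only on quenching, so that over-addition is excluded and C6'' is untouched.

Step 12
Reactants: 22 (E)-1-{3-[(2E,6R)-6-hydroxy-3,7-dimethylocta-2,7-dien-1-yl]-2,4-bis(methoxymethoxy)phenyl}-3-[4-(methoxymethoxy)phenyl]prop-2-en-1-one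
Product: 23 (E)-1-{2,4-dihydroxy-3-[(2E,6R)-6-hydroxy-3,7-dimethylocta-2,7-dien-1-yl]phenyl}-3-(4-hydroxyphenyl)prop-2-en-1-one (target)
Conditions: HCl (cat., dilute), MeOH, 40 °C
Reagents that add atoms: none
Why: Acid-catalysed acetal methanolysis removes phenolic MOM groups under conditions mild enough for geranyl-type chalcones, and the C6'' carbinol should keep its configuration because its ionisation would give an allyl cation with only secondary and primary termini.

Compound list
1 | resorcinol | Oc1cccc(O)c1 | starting material
2 | 1,3-bis(methoxymethoxy)benzene | COCOc1cccc(OCOC)c1 | intermediate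
3 | prenyl bromide (1-bromo-3-methylbut-2-ene) | CC(C)=CCBr | starting material
4 | [2,6-bis(methoxymethoxy)phenyl]lithium (not isolated) | COCOc1cccc(OCOC)c1[Li] | intermediate
5 | 1,3-bis(methoxymethoxy)-2-(3-methylbut-2-en-1-yl)benzene | COCOc1cccc(OCOC)c1CC=C(C)C | intermediate
6 | 3-{[2,6-bis(methoxymethoxy)phenyl]methyl}-2,2-dimethyloxirane (racemic) | COCOc1cccc(OCOC)c1CC1OC1(C)C | intermediate
7 | 3-{[3-bromo-2,6-bis(methoxymethoxy)phenyl]methyl}-2,2-dimethyloxirane (racemic) | COCOc1ccc(Br)c(OCOC)c1CC1OC1(C)C | intermediate
8 | 1-[3-bromo-2,6-bis(methoxymethoxy)phenyl]-3-methylbut-3-en-2-ol (racemic) | COCOc1ccc(Br)c(OCOC)c1CC(O)C(C)=C | intermediate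
9 | 3-methylbut-3-en-2-one | CC(=O)C(C)=C | starting material
10 | 3,3-dimethoxy-2-methylbut-1-ene (not isolated) | C=C(C)C(C)(OC)OC | intermediate
11 | 2-methoxy-3-methylbuta-1,3-diene | C=C(OC)C(C)=C | intermediate
12 | mixed methyl/allyl ketal of 9 with 8 (not isolated, diastereomer mixture) | COCOc1ccc(Br)c(OCOC)c1CC(OC(C)(OC)C(C)=C)C(C)=C | intermediate
13 | 3-methylbuta-1,3-dien-2-yl ether of 8 (not isolated, racemic) | COCOc1ccc(Br)c(OCOC)c1CC(OC(=C)C(C)=C)C(C)=C | intermediate
14 | (E)-8-[3-bromo-2,6-bis(methoxymethoxy)phenyl]-2,6-dimethylocta-1,6-dien-3-one | C=C(C)C(=O)CC/C(C)=C/Cc1c(OCOC)ccc(Br)c1OCOC | intermediate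
15 | (3R,6E)-8-[3-bromo-2,6-bis(methoxymethoxy)phenyl]-2,6-dimethylocta-1,6-dien-3-ol | C=C(C)[C@H](O)CC/C(C)=C/Cc1c(OCOC)ccc(Br)c1OCOC | intermediate
16 | 4-hydroxybenzaldehyde | O=Cc1ccc(O)cc1 | starting material
17 | 4-(methoxymethoxy)benzaldehyde | COCOc1ccc(C=O)cc1 | intermediate
18 | diethyl {2-[methoxy(methyl)amino]-2-oxoethyl}phosphonate | CCOP(=O)(CC(=O)N(C)OC)OCC | starting material
19 | (E)-N-methoxy-3-[4-(methoxymethoxy)phenyl]-N-methylprop-2-enamide | CON(C)C(=O)/C=C/c1ccc(OCOC)cc1 | intermediate
20 | lithium alkoxide/aryllithium from 15 (not isolated) | C=C(C)[C@H](O[Li])CC/C(C)=C/Cc1c(OCOC)ccc([Li])c1OCOC | intermediate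
21 | lithium hemiaminal adduct of 20 and 19 (not isolated, epimers at the new carbon) | C=C(C)[C@H](O[Li])CC/C(C)=C/Cc1c(OCOC)ccc(C(O[Li])(N(C)OC)/C=C/c2ccc(OCOC)cc2)c1OCOC | intermediate
22 | (E)-1-{3-[(2E,6R)-6-hydroxy-3,7-dimethylocta-2,7-dien-1-yl]-2,4-bis(methoxymethoxy)phenyl}-3-[4-(methoxymethoxy)phenyl]prop-2-en-1-one | C=C(C)[C@H](O)CC/C(C)=C/Cc1c(OCOC)ccc(C(=O)/C=C/c2ccc(OCOC)cc2)c1OCOC | intermediate
23 | (E)-1-{2,4-dihydroxy-3-[(2E,6R)-6-hydroxy-3,7-dimethylocta-2,7-dien-1-yl]phenyl}-3-(4-hydroxyphenyl)prop-2-en-1-one | C=C(C)[C@H](O)CC/C(C)=C/Cc1c(O)ccc(C(=O)/C=C/c2ccc(O)cc2)c1O | target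

Total step count: 12. Longest linear sequence: 9 (steps 1, 2, 3, 4, 5, 7, 8, 11, 12).

Steps most likely to fail

Step 7. The weak-acid enol-ether exchange may be slower than cationic or thermal consumption of the electron-rich diene. The liberated methanol may add to the new enone. The hydroxyl group may also transacetalise with the neighbouring MOM group. The fallback sets out from 8 and returns at 14, and it delivers the C5 unit as C2 plus C3. A Johnson orthoester Claisen rearrangement of 8 (triethyl orthoacetate, catalytic propionic acid, 140 °C) should give ethyl (E)-6-[3-bromo-2,6-bis(methoxymethoxy)phenyl]-4-methylhex-4-enoate F1 under the same chair control of the alkene geometry. Aminolysis with MeNH(OMe)·HCl and i-PrMgCl at −20 °C should give (E)-6-[3-bromo-2,6-bis(methoxymethoxy)phenyl]-N-methoxy-N,4-dimethylhex-4-enamide F2. Addition of isopropenylmagnesium bromide, which does not exchange with the electron-rich aryl bromide, then leads to 14.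

Step 5. Lewis-acid opening of the epoxide may proceed with participation of the ortho acetal oxygen, which would close a ring and lose a protecting group. It may also proceed with a hydride shift to a ketone instead of proton loss from the methyl group. The fallback sets out from 2 and returns at 8, and it avoids the epoxide altogether. Compound 2 is lithiated as in step 2, and 4 opens ethylene oxide to give 2-[2,6-bis(methoxymethoxy)phenyl]ethan-1-ol F3. NBS in MeCN brominates the alkene-free arene to give 2-[3-bromo-2,6-bis(methoxymethoxy)phenyl]ethan-1-ol F4. Dess–Martin oxidation gives 2-[3-bromo-2,6-bis(methoxymethoxy)phenyl]acetaldehyde F5. Addition of isopropenylmagnesium bromide at −78 °C gives racemic 8 in the same number of operations.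

Step 12. The freed phenols may cyclise under acid onto the C2''=C3'' alkene or onto the enone. Solvolysis or allylic transposition at C6'' may erode the configuration. The fallback sets out from 22 and returns at 23, and it replaces protic solvolysis by a protecting-group exchange under buffered, non-protic conditions. TMSOTf and 2,2'-bipyridyl in CH2Cl2 at 0 °C should convert the three aryl acetals into aryl silyl ethers and silylate the carbinol. This gives (E)-1-{3-[(2E,6R)-3,7-dimethyl-6-(trimethylsilyloxy)octa-2,7-dien-1-yl]-2,4-bis(trimethylsilyloxy)phenyl}-3-[4-(trimethylsilyloxy)phenyl]prop-2-en-1-one F6. Neutral hydrolysis of F6 in aqueous THF releases 23.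

Further compounds
F1 | step 7 | ethyl (E)-6-[3-bromo-2,6-bis(methoxymethoxy)phenyl]-4-methylhex-4-enoate | CCOC(=O)CC/C(C)=C/Cc1c(OCOC)ccc(Br)c1OCOC
F2 | step 7 | (E)-6-[3-bromo-2,6-bis(methoxymethoxy)phenyl]-N-methoxy-N,4-dimethylhex-4-enamide | CON(C)C(=O)CC/C(C)=C/Cc1c(OCOC)ccc(Br)c1OCOC
F3 | step 5 | 2-[2,6-bis(methoxymethoxy)phenyl]ethan-1-ol | COCOc1cccc(OCOC)c1CCO
F4 | step 5 | 2-[3-bromo-2,6-bis(methoxymethoxy)phenyl]ethan-1-ol | COCOc1ccc(Br)c(OCOC)c1CCO
F5 | step 5 | 2-[3-bromo-2,6-bis(methoxymethoxy)phenyl]acetaldehyde | COCOc1ccc(Br)c(OCOC)c1CC=O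
F6 | step 12 | (E)-1-{3-[(2E,6R)-3,7-dimethyl-6-(trimethylsilyloxy)octa-2,7-dien-1-yl]-2,4-bis(trimethylsilyloxy)phenyl}-3-[4-(trimethylsilyloxy)phenyl]prop-2-en-1-one | C=C(C)[C@H](O[Si](C)(C)C)CC/C(C)=C/Cc1c(O[Si](C)(C)C)ccc(C(=O)/C=C/c2ccc(O[Si](C)(C)C)cc2)c1O[Si](C)(C)C
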